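## The problem

Kanzonol S is a (2S)-flavanone: a phloroglucinol-type ring A fused to a dihydropyranone ring C, a catechol ring B on C2, and an (E)-4-acetoxy-3-methylbut-2-enyl chain on C8. The skeleton is small, so the difficulty lies in selectivity. C2 is the only stereocentre and nothing else in the molecule can direct it, so it must come from a chiral catalyst or a resolution. Once the C4 ketone is present, base erases C2 through retro-oxa-Michael opening to the chalcone. The chain must sit on C8 and not on C6, which means one of the two ortho oxygens of a symmetric phloroglucinol carbonyl compound has to be singled out as O1. The chain holds a trisubstituted (E)-alkene and a primary allylic acetate, which exclude hydrogenolysis, strong base, hydride reagents and hot protic acid (the C7 hydroxyl would cyclise onto the alkene), so the four phenols can only carry groups that leave under buffered fluoride. The enabling feature is ring C itself: O1, C8a, C4a and C4 are the four atoms of an ortho-quinone methide cut out of a salicylaldehyde, and C2–C3 is the vinyl group of a 3,4-dioxygenated styrene, so O1–C2 and C3–C4 can be formed in one [4+2] that also creates C2. C4 then arrives as a benzylic ether, one oxidation level below the ketone, which keeps the base-labile β-aryloxy ketone out of the route until the last two steps.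

## Retrosynthesis

**15 to 14.** The last operation frees the four phenols, so the first cut removes four O–Si bonds and leads to the fully silylated flavanone 14. Silyl ethers are preferred to benzyl ethers (hydrogenolysis would attack the chain), to acetal groups (acidic removal would cyclise the C7 hydroxyl onto the alkene) and to esters (their removal would not spare the chain acetate). Triisopropylsilyl goes on ring A and tert-butyldimethylsilyl on ring B. Compound 14 is no simpler in skeleton than 15, but every earlier step can be run in this form. The forward step must be a fluoride cleavage buffered so that no phenoxide opens ring C.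

**14 to 13 to 12.** The C4 ketone is traced to the benzylic alcohol 13 and then to the methyl ether 12. No skeletal bond is cut; only the oxidation level at C4 is lowered. This is preferred to carrying the ketone through ring formation, because a C4 ether is exactly what an o-quinone methide cycloaddition delivers. The price is two functional-group steps. The gain is that the C4 stereocentre of 12 is discarded, so only C2 must be right. The forward steps need an SN1 exchange of methoxy for hydroxy without elimination to the flav-3-ene, and a mild oxidation.

**12 to 6 plus 9.** Ring C of 12 is opened at O1–C2 and C3–C4. This gives salicylaldehyde 6 (ring A with the chain, O1 as its free hydroxyl, C4 as its formyl carbon) and styrene 9 (ring B with C2 and C3). The neighbouring cuts are weaker. Cutting O1–C2 alone gives a 2'-hydroxychalcone whose asymmetric oxa-Michael closure is reversible. Cutting the C2–aryl bond gives a chromone that would first have to be built with the chain in place. The double cut joins two fragments of similar size, each a few steps from a commercial aldehyde, and forms the ring and the stereocentre together. The forward reaction must ionise 6, through its acetal 10, to cation 11, add 9 in the right orientation, and fix C2 through a chiral counter-anion.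

**6 to 5 to 4 plus 3.** In 6 the two O–Si bonds are cut first, giving triol 5. Then the aryl–CH2 bond of the chain is cut, giving 2,4,6-trihydroxybenzaldehyde 4 and allylic chloride 3. Alkylating the symmetric 4 before any hydroxyl is differentiated means either of two equivalent carbons gives the same product. The choice between O1 and the C5 oxygen is left to the silylation, where the hydroxyl wedged between chain and formyl group is the most hindered and stays free. The reverse order would need an ortho-selective C-alkylation of a protected salicylaldehyde, which is reliable only by a longer Claisen route. The forward steps need C- over O-alkylation, mono- over dialkylation, and site-selective silylation.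

**3 to 2 to 1.** Chloride 3 is the acetate of alcohol 2, and 2 comes from isoprene monoxide 1 by cutting the C–Cl bond with allylic transposition. The whole chain, with its E geometry and its acetate, thus comes from a commercial five-carbon epoxide in two steps. Late allylic oxidation of a prenyl group beside an aldehyde and phenols is avoided. The forward step needs an E-selective conjugate opening of the vinyl oxirane.

**9 to 8 to 7.** Styrene 9 is cut at its C=C bond to aldehyde 8, and 8 at its two O–Si bonds to 3,4-dihydroxybenzaldehyde 7. Both steps are routine. The silyl ethers keep the arene electron-rich enough to stabilise positive charge at C2 in the key step, and they leave in the same final operation as the ring-A groups.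

## Roads not taken

**Alternative 1:** The cut is the C4a–C5 bond of ring A, so ring A is grown on a preformed, enantiopure ring C. The precursor A2 is a (2S)-2-aryl-2,3-dihydro-4H-pyran-4-one whose C6 carries a carbon bearing both the chain and a 2,2-dimethyl-1,3-dioxin-4-one. Heating A2 would unmask an acylketene that acylates the nucleophilic enol-ether carbon of the pyranone (the future C4a). The resulting cyclohexanedione tautomerises to the 5,7-dihydroxyarene A1, which is the target with its catechol still silylated.
- Merits: the chain is on C8 by construction, ring A needs no protecting groups, C2 can come from a well-established asymmetric hetero-Diels–Alder reaction, and A1 is one step from the target.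
- Weak points: A2 must be assembled linearly, and the chain has to be introduced at a carbon flanked by two vinylogous esters, where dialkylation and O-alkylation compete. The acylketene can also be trapped on oxygen or add across the enol ether as a heterodiene. The thermolysis is run on a substrate holding an allylic acetate and a β-aryloxy ketone.
- Comparison: this road is better in regiochemical certainty and in the precedent behind C2. The chosen plan sets against it a commercial ring A, a convergent union of two short fragments, and a key step that makes ring C and C2 together, so the route is considerably shorter.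

**Alternative 2:** The cuts are C2–C3 and O1–C8a, so ring C is made before ring A. Aldehyde 8 of the present route and 1-methoxy-3-(trimethylsilyloxy)butadiene A4 would combine under Ti(OiPr)4 and a 1,1'-bi-2-naphthol enantiomer to give dihydropyranone A3.
- Merits: the asymmetric hetero-Diels–Alder reaction of aromatic aldehydes with this diene is one of the most dependable ways to set an aryl-bearing stereocentre next to oxygen. In this respect it is clearly superior to the key step chosen here, which has no precedent as an enantioselective reaction.
- Weak points: A3 holds only rings B and C. Ring A, with two hydroxyls and the chain, must then be annulated onto the enol-ether double bond, which needs four more carbons in the right oxidation pattern and leads back to a precursor of the A2 type. During that work C2 sits β to an enone carbonyl and is exposed to retro-oxa-Michael loss under the basic conditions needed to functionalise the future C8a.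
- Comparison: stereocontrol is secured early and cheaply, but the key step builds the smallest part of the complexity and leaves the longest way. The chosen plan concentrates the risk in one step that delivers the whole skeleton, and keeps a resolution in reserve.

**Alternative 3:** The cuts are C8a–C8, C7–C6 and C8a–C4a of ring A. Heating 3-ethoxycyclobutenone A6 with the chain-bearing siloxyalkyne A7 would give phenol A5 by a Danheiser benzannulation (ring opening to a vinylketene, [2+2] addition, second ring opening, 6π closure).
- Merits: every substituent of ring A is placed without ambiguity. The free hydroxyl (future O1) is next to the chain, the C7 oxygen is a silyl ether and the C5 oxygen an ethyl ether, so the C6/C8 question never arises. This is better than the steric argument on which the silylation of the chosen plan rests. After ortho-formylation A5 could even enter the chosen key step.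
- Weak points: the step builds a ring that can be bought in oxidised form as 4. A7 needs several steps of its own. A5 lacks the C4 carbon. The ethyl ether on the C5 oxygen must finally be cleaved by a Lewis acid in the presence of the allylic acetate and of a C7 hydroxyl poised to cyclise onto the alkene. The primary silyl ether must be exchanged for the acetate. Ring C and C2 remain unsolved.
- Comparison: regiocontrol is superior, at the cost of many extra steps and a harsh dealkylation. The chosen plan answers the same question with one selective silylation and holds a regiochemically unambiguous fallback.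

Key step: step 7

## Route

Assumption: the sense of induction of the chiral acid in step 7 cannot be predicted, so the catalyst enantiomer that gives the (2S) series is to be found by trial; racemic 1 is used because its stereocentre is lost in step 1.

Step 1
Reactants: 1 2-methyl-2-vinyloxirane (isoprene monoxide, racemic)
Product: 2 (E)-4-chloro-2-methylbut-2-en-1-ol
Conditions: TiCl4, CH2Cl2, −85 °C; then 1 M HCl
Reagents that add atoms: titanium tetrachloride, Cl[Ti](Cl)(Cl)Cl
Why: Conjugate (SN2') opening of a vinyl oxirane by a Lewis-acidic chloride source; chloride enters at the vinyl terminus as the titanium-bound oxygen leaves, and the E alkene is the documented outcome, the vinyl terminus reacting anti to the oxirane CH2.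

Step 2
Reactants: 2 (E)-4-chloro-2-methylbut-2-en-1-ol
Product: 3 (E)-4-chloro-2-methylbut-2-enyl acetate
Conditions: Ac2O, pyridine, DMAP (cat.), CH2Cl2, 0 °C
Reagents that add atoms: acetic anhydride, CC(=O)OC(C)=O
Why: Standard DMAP-catalysed acetylation of a primary alcohol; at 0 °C and short reaction time the allylic chloride is not displaced.

Step 3
Reactants: 4 2,4,6-trihydroxybenzaldehyde; 3 (E)-4-chloro-2-methylbut-2-enyl acetate
Product: 5 3-[(E)-4-acetoxy-3-methylbut-2-enyl]-2,4,6-trihydroxybenzaldehyde
Conditions: DBU, NaI (cat.), THF, 0 °C to rt (4 in excess)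
Reagents that add atoms: none
Why: C-alkylation of the ambident phloroglucinol anion with an allylic halide, the reaction type used for C-prenylation of acylphloroglucinols; C3 and C5 of 4 are equivalent, so mono-C-alkylation gives one regioisomer, and direct iodide-assisted SN2 displacement at the primary allylic carbon keeps the E alkene.

Step 4
Reactants: 5 3-[(E)-4-acetoxy-3-methylbut-2-enyl]-2,4,6-trihydroxybenzaldehyde
Product: 6 3-[(E)-4-acetoxy-3-methylbut-2-enyl]-2-hydroxy-4,6-bis(triisopropylsilyloxy)benzaldehyde
Conditions: TIPSCl (2.1 equiv), imidazole, DMF, 0 °C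
Reagents that add atoms: chlorotriisopropylsilane, CC(C)[Si](Cl)(C(C)C)C(C)C
Why: Silylation of phenols with a bulky chlorosilane; the unchelated para hydroxyl reacts first and the less hindered of the two ortho hydroxyls second, leaving the hydroxyl wedged between chain and formyl group as the hydrogen-bonded chelate.

Step 5
Reactants: 7 3,4-dihydroxybenzaldehyde
Product: 8 3,4-bis(tert-butyldimethylsilyloxy)benzaldehyde
Conditions: TBSCl, imidazole, DMF, rt
Reagents that add atoms: tert-butylchlorodimethylsilane, CC(C)(C)[Si](C)(C)Cl
Why: Standard imidazole-promoted silylation of both catechol hydroxyls.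

Step 6
Reactants: 8 3,4-bis(tert-butyldimethylsilyloxy)benzaldehyde
Product: 9 3,4-bis(tert-butyldimethylsilyloxy)styrene
Conditions: Ph3PCH3Br, n-BuLi, THF, 0 °C to rt
Reagents that add atoms: methyltriphenylphosphonium bromide, C[P+](c1ccccc1)(c1ccccc1)c1ccccc1.[Br-]
Why: Wittig methylenation of an aromatic aldehyde with the non-stabilised ylide; aryl silyl ethers tolerate the preformed ylide.

Step 7
Reactants: 6 3-[(E)-4-acetoxy-3-methylbut-2-enyl]-2-hydroxy-4,6-bis(triisopropylsilyloxy)benzaldehyde; 9 3,4-bis(tert-butyldimethylsilyloxy)styrene
Product: 12 (2S,4S)-8-[(E)-4-acetoxy-3-methylbut-2-enyl]-2-[3,4-bis(tert-butyldimethylsilyloxy)phenyl]-4-methoxy-5,7-bis(triisopropylsilyloxy)chromane, via dimethyl acetal 10 (not isolated), via O-protonated methoxy o-quinone methide 11 (not isolated)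
Conditions: chiral imidodiphosphorimidate (IDPi) Brønsted acid (5 mol%, enantiomer selected for 2S), HC(OMe)3 (1.5 equiv), 9 (2 equiv), 5 Å MS, CH2Cl2, −60 °C
Reagents that add atoms: trimethyl orthoformate, COC(OC)OC
Why: Proposed new method: the acid and trimethyl orthoformate turn the chelated aldehyde into acetal 10, which ionises to the aryl(methoxy)carbenium ion 11 (an O-protonated 4-methoxy o-quinone methide) held to the chiral imidodiphosphorimidate anion by ion pairing and by the hydrogen bond of the free C2 hydroxyl; the closest known reactions are the achiral-acid three-component synthesis of racemic 2,4-cis-4-alkoxyflavans from salicylaldehydes, orthoformates and styrenes, and confined chiral acid catalysis of intramolecular o-quinone methide [4+2] cycloadditions and of styrene Prins reactions. Styrene 9 attacks the cationic carbon with its CH2 terminus (C3–C4 bond) and the phenolic oxygen then collapses on the developing 4-silyloxybenzylic cation (O1–C2 bond), an asynchronous inverse-demand hetero-Diels–Alder reaction. Ring C is thus closed by intermolecular [4+2] cycloaddition, the ring-closing event being six-membered O1–C2 bond formation. C4 is set by the face of 11 that the anion leaves open, and C2 follows from the endo approach of the aryl group, which places aryl and methoxy cis and pseudo-equatorial; since C4 is erased later, the cis isomer must be separated from any trans isomer at this stage, because the two would give opposite C2 configurations of the ketone. Regiochemistry needs no further control: only the hydroxyl next to the chain is free, so the chain ends on C8, and the polarisation of 9 sends its benzylic carbon to oxygen. Chemoselectivity for 9 over the chain alkene rests on the latter being trisubstituted, hindered and deactivated by the allylic acetate, and on the low temperature and the excess of 9.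

Step 8
Reactants: 12 (2S,4S)-8-[(E)-4-acetoxy-3-methylbut-2-enyl]-2-[3,4-bis(tert-butyldimethylsilyloxy)phenyl]-4-methoxy-5,7-bis(triisopropylsilyloxy)chromane
Product: 13 (2S)-8-[(E)-4-acetoxy-3-methylbut-2-enyl]-2-[3,4-bis(tert-butyldimethylsilyloxy)phenyl]-5,7-bis(triisopropylsilyloxy)chroman-4-ol (both C4 epimers)
Conditions: PPTS (cat.), THF/H2O (4:1), rt
Reagents that add atoms: water, O
Why: SN1 solvolysis of a benzylic ether whose cation is stabilised by three ortho/para oxygens of ring A; water in large excess drives the exchange, C2 is not involved, and the C4 configuration is immaterial because it is oxidised next.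

Step 9
Reactants: 13 (2S)-8-[(E)-4-acetoxy-3-methylbut-2-enyl]-2-[3,4-bis(tert-butyldimethylsilyloxy)phenyl]-5,7-bis(triisopropylsilyloxy)chroman-4-ol
Product: 14 (2S)-8-[(E)-4-acetoxy-3-methylbut-2-enyl]-2-[3,4-bis(tert-butyldimethylsilyloxy)phenyl]-5,7-bis(triisopropylsilyloxy)chroman-4-one
Conditions: Dess–Martin periodinane, pyridine, CH2Cl2, 0 °C to rt
Reagents that add atoms: none
Why: Dess–Martin oxidation of a secondary benzylic alcohol to the aryl ketone under buffered, non-basic conditions that leave alkene, acetate, silyl ethers and the C2 stereocentre untouched.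

Step 10
Reactants: 14 (2S)-8-[(E)-4-acetoxy-3-methylbut-2-enyl]-2-[3,4-bis(tert-butyldimethylsilyloxy)phenyl]-5,7-bis(triisopropylsilyloxy)chroman-4-one
Product: 15 Kanzonol S, (2S)-8-[(E)-4-acetoxy-3-methylbut-2-enyl]-2-(3,4-dihydroxyphenyl)-5,7-dihydroxychroman-4-one
Conditions: TBAF, AcOH (1:1), THF, 0 °C to rt
Reagents that add atoms: none
Why: Fluoride cleavage of four aryl silyl ethers; acetic acid buffering keeps the phenoxide concentration low, so that neither retro-oxa-Michael opening (racemisation at C2) nor loss of the acetate should occur.

## Compound list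

1 | 2-methyl-2-vinyloxirane (isoprene monoxide, racemic) | CC1(C=C)CO1 | starting material
2 | (E)-4-chloro-2-methylbut-2-en-1-ol | OC/C(C)=C/CCl | intermediate
3 | (E)-4-chloro-2-methylbut-2-enyl acetate | CC(=O)OC/C(C)=C/CCl | intermediate
4 | 2,4,6-trihydroxybenzaldehyde | O=Cc1c(O)cc(O)cc1O | starting material
5 | 3-[(E)-4-acetoxy-3-methylbut-2-enyl]-2,4,6-trihydroxybenzaldehyde | CC(=O)OC/C(C)=C/Cc1c(O)cc(O)c(C=O)c1O | intermediate
6 | 3-[(E)-4-acetoxy-3-methylbut-2-enyl]-2-hydroxy-4,6-bis(triisopropylsilyloxy)benzaldehyde | CC(=O)OC/C(C)=C/Cc1c(O[Si](C(C)C)(C(C)C)C(C)C)cc(O[Si](C(C)C)(C(C)C)C(C)C)c(C=O)c1O | intermediate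
7 | 3,4-dihydroxybenzaldehyde | O=Cc1ccc(O)c(O)c1 | starting material
8 | 3,4-bis(tert-butyldimethylsilyloxy)benzaldehyde | O=Cc1ccc(O[Si](C)(C)C(C)(C)C)c(O[Si](C)(C)C(C)(C)C)c1 | intermediate
9 | 3,4-bis(tert-butyldimethylsilyloxy)styrene | C=Cc1ccc(O[Si](C)(C)C(C)(C)C)c(O[Si](C)(C)C(C)(C)C)c1 | intermediate
10 | dimethyl acetal of 6 | CC(=O)OC/C(C)=C/Cc1c(O[Si](C(C)C)(C(C)C)C(C)C)cc(O[Si](C(C)C)(C(C)C)C(C)C)c(C(OC)OC)c1O | intermediate (not isolated)
11 | aryl(methoxy)carbenium ion of 6 (O-protonated 4-methoxy o-quinone methide; counter-ion is the chiral imidodiphosphorimidate anion) | CC(=O)OC/C(C)=C/Cc1c(O[Si](C(C)C)(C(C)C)C(C)C)cc(O[Si](C(C)C)(C(C)C)C(C)C)c(/C=[O+]/C)c1O | intermediate (not isolated)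
12 | (2S,4S)-8-[(E)-4-acetoxy-3-methylbut-2-enyl]-2-[3,4-bis(tert-butyldimethylsilyloxy)phenyl]-4-methoxy-5,7-bis(triisopropylsilyloxy)chromane (2,4-cis) | CC(=O)OC/C(C)=C/Cc1c(O[Si](C(C)C)(C(C)C)C(C)C)cc(O[Si](C(C)C)(C(C)C)C(C)C)c2c1O[C@H](c1ccc(O[Si](C)(C)C(C)(C)C)c(O[Si](C)(C)C(C)(C)C)c1)C[C@@H]2OC | intermediate
13 | (2S)-8-[(E)-4-acetoxy-3-methylbut-2-enyl]-2-[3,4-bis(tert-butyldimethylsilyloxy)phenyl]-5,7-bis(triisopropylsilyloxy)chroman-4-ol (both C4 epimers) | CC(=O)OC/C(C)=C/Cc1c(O[Si](C(C)C)(C(C)C)C(C)C)cc(O[Si](C(C)C)(C(C)C)C(C)C)c2c1O[C@H](c1ccc(O[Si](C)(C)C(C)(C)C)c(O[Si](C)(C)C(C)(C)C)c1)CC2O | intermediate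
14 | (2S)-8-[(E)-4-acetoxy-3-methylbut-2-enyl]-2-[3,4-bis(tert-butyldimethylsilyloxy)phenyl]-5,7-bis(triisopropylsilyloxy)chroman-4-one | CC(=O)OC/C(C)=C/Cc1c(O[Si](C(C)C)(C(C)C)C(C)C)cc(O[Si](C(C)C)(C(C)C)C(C)C)c2c1O[C@H](c1ccc(O[Si](C)(C)C(C)(C)C)c(O[Si](C)(C)C(C)(C)C)c1)CC2=O | intermediate
15 | Kanzonol S, (2S)-8-[(E)-4-acetoxy-3-methylbut-2-enyl]-2-(3,4-dihydroxyphenyl)-5,7-dihydroxychroman-4-one | CC(=O)OC/C(C)=C/Cc1c(O)cc(O)c2c1O[C@H](c1ccc(O)c(O)c1)CC2=O | target

## Step count and risks

Total: 10 steps. Longest linear sequence: 8 steps (steps 1, 2, 3, 4, 7, 8, 9, 10).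

**Step 7 (key step, proposed new method).**
- What may go wrong: facial discrimination by the counter-anion may be insufficient, because the cation is large and only loosely held. A background reaction through any achiral acid would give racemic product. The electron-rich styrene may oligomerise cationically. The chain alkene may be drawn in, or the free hydroxyl may cyclise onto it. Reversible ionisation at C4 and C2 could erode the cis selectivity, which carries the optical purity of C2.
- Fallback (known chemistry), from 6 and 9 back to 14: the same three-component cycloaddition is run with an achiral acid such as Yb(OTf)3, giving racemic 2,4-cis-4-methoxyflavan F1. Hydrolysis and oxidation as in steps 8 and 9 give racemic flavan-4-ol F2 and racemic flavanone F3. F3 is then resolved kinetically by Noyori–Ikariya asymmetric transfer hydrogenation with RuCl(p-cymene)[(R,R)-TsDPEN] in HCO2H/Et3N. This should reduce the (2R)-ketone to the (2R,4R)-cis-flavan-4-ol F4 and leave the (2S)-ketone, which is compound 14. Half of the material is sacrificed.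

**Step 3.**
- What may go wrong: O-alkylation, double C-alkylation or dearomatising alkylation of the very nucleophilic phloroglucinol anion, and slow displacement of the chloride.
- Fallback, from 4 and 1 back to 5: Tsuji–Trost addition of 4 to isoprene monoxide 1 with Pd(PPh3)4 (zerovalent palladium) in THF, where O-allyl products can re-ionise and funnel to the C-allyl compound. This gives 3-[(E)-4-hydroxy-3-methylbut-2-enyl]-2,4,6-trihydroxybenzaldehyde F5. Acetylation of its primary alcohol with Candida antarctica lipase B and vinyl acetate, which leaves phenols alone, gives 5. The E/Z ratio of the π-allyl addition would have to be checked and the isomers separated.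

**Step 4.**
- What may go wrong: silylation at the wrong ortho hydroxyl (poor site selectivity between the two formyl-flanking hydroxyls), which would later place the chain on C6.
- Fallback, from 4 back to 6: the hydroxyls are differentiated before the chain exists. Bis-silylation of symmetric 4 (TIPSCl, imidazole) gives 2-hydroxy-4,6-bis(triisopropylsilyloxy)benzaldehyde F6 without ambiguity. Mitsunobu O-allylation (allyl alcohol, PPh3, DIAD) gives 2-allyloxy-4,6-bis(triisopropylsilyloxy)benzaldehyde F7. Thermal aromatic Claisen rearrangement, which can only reach C3, gives 3-allyl-2-hydroxy-4,6-bis(triisopropylsilyloxy)benzaldehyde F8. Cross-metathesis of F8 with 2-methylallyl acetate (second-generation Hoveyda–Grubbs catalyst) gives 6. The alkene geometry of the metathesis is only moderately biased towards E, so the isomers would have to be separated.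

**Step 8.**
- What may go wrong: loss of a proton from the C4 cation to give the flav-3-ene instead of capture by water, or capture of the cation by an arene.
- Fallback, from 12 back to 14: direct oxidation of the benzylic methyl ether with DDQ in CH2Cl2/pH 7 buffer (hydride abstraction at C4, hydration of the oxocarbenium ion, loss of methanol). This by-passes 13 and step 9 and creates no compound outside the list (F0).

## Further compounds

F1 | step 7 | racemic 2,4-cis-8-[(E)-4-acetoxy-3-methylbut-2-enyl]-2-[3,4-bis(tert-butyldimethylsilyloxy)phenyl]-4-methoxy-5,7-bis(triisopropylsilyloxy)chromane | CC(=O)OC/C(C)=C/Cc1c(O[Si](C(C)C)(C(C)C)C(C)C)cc(O[Si](C(C)C)(C(C)C)C(C)C)c2c1OC(c1ccc(O[Si](C)(C)C(C)(C)C)c(O[Si](C)(C)C(C)(C)C)c1)CC2OC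
F2 | step 7 | racemic 8-[(E)-4-acetoxy-3-methylbut-2-enyl]-2-[3,4-bis(tert-butyldimethylsilyloxy)phenyl]-5,7-bis(triisopropylsilyloxy)chroman-4-ol (C4 epimers) | CC(=O)OC/C(C)=C/Cc1c(O[Si](C(C)C)(C(C)C)C(C)C)cc(O[Si](C(C)C)(C(C)C)C(C)C)c2c1OC(c1ccc(O[Si](C)(C)C(C)(C)C)c(O[Si](C)(C)C(C)(C)C)c1)CC2O
F3 | step 7 | racemic 8-[(E)-4-acetoxy-3-methylbut-2-enyl]-2-[3,4-bis(tert-butyldimethylsilyloxy)phenyl]-5,7-bis(triisopropylsilyloxy)chroman-4-one | CC(=O)OC/C(C)=C/Cc1c(O[Si](C(C)C)(C(C)C)C(C)C)cc(O[Si](C(C)C)(C(C)C)C(C)C)c2c1OC(c1ccc(O[Si](C)(C)C(C)(C)C)c(O[Si](C)(C)C(C)(C)C)c1)CC2=O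
F4 | step 7 | (2R,4R)-8-[(E)-4-acetoxy-3-methylbut-2-enyl]-2-[3,4-bis(tert-butyldimethylsilyloxy)phenyl]-5,7-bis(triisopropylsilyloxy)chroman-4-ol (2,4-cis) | CC(=O)OC/C(C)=C/Cc1c(O[Si](C(C)C)(C(C)C)C(C)C)cc(O[Si](C(C)C)(C(C)C)C(C)C)c2c1O[C@@H](c1ccc(O[Si](C)(C)C(C)(C)C)c(O[Si](C)(C)C(C)(C)C)c1)C[C@H]2O
F5 | step 3 | 3-[(E)-4-hydroxy-3-methylbut-2-enyl]-2,4,6-trihydroxybenzaldehyde | OC/C(C)=C/Cc1c(O)cc(O)c(C=O)c1O
F6 | step 4 | 2-hydroxy-4,6-bis(triisopropylsilyloxy)benzaldehyde | O=Cc1c(O)cc(O[Si](C(C)C)(C(C)C)C(C)C)cc1O[Si](C(C)C)(C(C)C)C(C)C
F7 | step 4 | 2-allyloxy-4,6-bis(triisopropylsilyloxy)benzaldehyde | C=CCOc1cc(O[Si](C(C)C)(C(C)C)C(C)C)cc(O[Si](C(C)C)(C(C)C)C(C)C)c1C=O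
F8 | step 4 | 3-allyl-2-hydroxy-4,6-bis(triisopropylsilyloxy)benzaldehyde | C=CCc1c(O[Si](C(C)C)(C(C)C)C(C)C)cc(O[Si](C(C)C)(C(C)C)C(C)C)c(C=O)c1O
F0 | step 8 | none | none
A1 | alternative 1 | (2S)-3',4'-bis(O-tert-butyldimethylsilyl) Kanzonol S | CC(=O)OC/C(C)=C/Cc1c(O)cc(O)c2c1O[C@H](c1ccc(O[Si](C)(C)C(C)(C)C)c(O[Si](C)(C)C(C)(C)C)c1)CC2=O
A2 | alternative 1 | (2S)-6-[(E)-5-acetoxy-1-(2,2-dimethyl-4-oxo-4H-1,3-dioxin-6-yl)-4-methylpent-3-enyl]-2-[3,4-bis(tert-butyldimethylsilyloxy)phenyl]-2,3-dihydro-4H-pyran-4-one (epimers at the side-chain carbon) | CC(=O)OC/C(C)=C/CC(C1=CC(=O)OC(C)(C)O1)C1=CC(=O)C[C@@H](c2ccc(O[Si](C)(C)C(C)(C)C)c(O[Si](C)(C)C(C)(C)C)c2)O1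
A3 | alternative 2 | (2S)-2-[3,4-bis(tert-butyldimethylsilyloxy)phenyl]-2,3-dihydro-4H-pyran-4-one | O=C1C=CO[C@H](c2ccc(O[Si](C)(C)C(C)(C)C)c(O[Si](C)(C)C(C)(C)C)c2)C1
A4 | alternative 2 | (E)-1-methoxy-3-(trimethylsilyloxy)buta-1,3-diene | CO/C=C/C(=C)O[Si](C)(C)C
A5 | alternative 3 | 2-[(E)-4-(tert-butyldimethylsilyloxy)-3-methylbut-2-enyl]-5-ethoxy-3-(triisopropylsilyloxy)phenol | Oc1cc(OCC)cc(O[Si](C(C)C)(C(C)C)C(C)C)c1C/C=C(\C)CO[Si](C)(C)C(C)(C)C
A6 | alternative 3 | 3-ethoxycyclobut-2-en-1-one | CCOC1=CC(=O)C1
A7 | alternative 3 | (E)-6-(tert-butyldimethylsilyloxy)-5-methyl-1-(triisopropylsilyloxy)hex-4-en-1-yne | CC(C)[Si](C(C)C)(C(C)C)OC#CC/C=C(\C)CO[Si](C)(C)C(C)(C)C
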